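**Plan**
- Retrosynthesis: after removal of the two MOM ethers, ring C is cut at O1–C8a and C4–C4a. These bonds end on adjacent carbons of ring A, the two ends of a C4a–C8a aryne, and the C5 oxygen beside C4a directs the addition.
- This leaves a ring A ortho-silylaryl triflate and an (S)-β-hydroxy ester that carries ring B, C2, C3 and C4.
- Forward: ring A is built from 5-methoxyresorcinol by two carbamate-directed ortho-metalations (silicon at C4a, prenyl at C8) and triflation. The ester is made from 3'-hydroxy-4'-methoxyacetophenone by Claisen condensation and asymmetric transfer hydrogenation.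
- The fragments are joined and ring C, the only ring made, is closed in one aryne insertion–acylation; acid then frees both phenols.
- Stereochemistry: C2 (S) is set by the ruthenium-catalysed ketone reduction and carried through the annulation with retention, because its C–O bond is never broken.

Key step: step 10

Remark on the chemistry: flavanone numbering (O1, C2, C3, C4, C4a, C5 to C8, C8a; ring B primed) is used for all ring A intermediates, prenyl means 3-methylbut-2-en-1-yl, and the aryl ketone model of the transfer hydrogenation is assumed to hold for β-keto ester 14.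

Step 1
Reactants: 1 5-methoxyresorcinol
Product: 2 3-methoxy-5-(methoxymethoxy)phenol
Conditions: MOMCl (1.0 equiv), i-Pr2NEt, CH2Cl2, 0 °C to rt
Reagents that add atoms: chloromethyl methyl ether, COCCl
Why: O-alkylation of a phenol (MOM ether formation); the two hydroxyls are equivalent, so one equivalent of MOMCl should give the mono-ether as the main product, with the bis-ether and recovered 1 separable and recyclable.

Step 2
Reactants: 2 3-methoxy-5-(methoxymethoxy)phenol
Product: 3 3-methoxy-5-(methoxymethoxy)phenyl N,N-diethylcarbamate
Conditions: Et2NCOCl, K2CO3, MeCN, reflux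
Reagents that add atoms: N,N-diethylcarbamoyl chloride, CCN(CC)C(Cl)=O
Why: O-acylation of the phenoxide (carbamate formation) puts the strongest oxygen-based directing group for ortho-metalation on the oxygen that will later carry the triflate.

Step 3
Reactants: 3 3-methoxy-5-(methoxymethoxy)phenyl N,N-diethylcarbamate
Product: 5 5-methoxy-3-(methoxymethoxy)-2-(trimethylsilyl)phenyl N,N-diethylcarbamate, via aryllithium 4 (not isolated)
Conditions: s-BuLi, TMEDA, THF, −78 °C; then TMSCl, −78 °C to rt
Reagents that add atoms: chlorotrimethylsilane, C[Si](C)(C)Cl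
Why: Directed ortho-metalation: the C–H flanked by the carbamate and the MOM ether (C4a) has the two strongest cooperating directing groups and should be lithiated first, the aryllithium resists anionic ortho-Fries rearrangement at −78 °C, and TMSCl silylates it.

Step 4
Reactants: 5 5-methoxy-3-(methoxymethoxy)-2-(trimethylsilyl)phenyl N,N-diethylcarbamate; 6 prenyl bromide
Product: 8 3-methoxy-5-(methoxymethoxy)-2-prenyl-6-(trimethylsilyl)phenyl N,N-diethylcarbamate, via aryllithium 7 (not isolated)
Conditions: s-BuLi, TMEDA, THF, −78 °C; then CuBr·SMe2 (10 mol %), prenyl bromide, −78 to −30 °C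
Reagents that add atoms: none
Why: Second directed ortho-metalation with the more acidic site blocked by silicon: the carbamate, helped by the C7 methoxy group, directs lithiation to C8, and the aryllithium is alkylated at the primary carbon of the allylic bromide (copper-catalysed SN2 coupling) while the cold mixture suppresses carbamoyl migration.

Step 5
Reactants: 8 3-methoxy-5-(methoxymethoxy)-2-prenyl-6-(trimethylsilyl)phenyl N,N-diethylcarbamate
Product: 9 3-methoxy-5-(methoxymethoxy)-2-prenyl-6-(trimethylsilyl)phenol
Conditions: LiAlH4, THF, 0 °C to reflux; aq. KNaC4H4O6 (potassium sodium tartrate) work-up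
Reagents that add atoms: none
Why: Reductive cleavage of the aryl carbamate: hydride adds to the carbamate carbonyl, the phenoxide is expelled and the formamide left behind is reduced to the amine, and the non-acidic work-up protects the electron-rich aryl–silicon bond and the MOM ether.

Step 6
Reactants: 9 3-methoxy-5-(methoxymethoxy)-2-prenyl-6-(trimethylsilyl)phenol
Product: 10 3-methoxy-5-(methoxymethoxy)-2-prenyl-6-(trimethylsilyl)phenyl trifluoromethanesulfonate
Conditions: PhNTf2, DBU, MeCN, 0 °C to rt
Reagents that add atoms: N-phenylbis(trifluoromethanesulfonimide), O=S(=O)(N(c1ccccc1)S(=O)(=O)C(F)(F)F)C(F)(F)F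
Why: O-sulfonylation (triflation) of the phenoxide with a mild triflyl donor under non-acidic conditions is the usual last step in making ortho-silylaryl triflates and should tolerate the flanking silyl and prenyl groups.

Step 7
Reactants: 11 3'-hydroxy-4'-methoxyacetophenone
Product: 12 1-[4-methoxy-3-(methoxymethoxy)phenyl]ethan-1-one
Conditions: MOMCl, i-Pr2NEt, CH2Cl2, 0 °C to rt
Reagents that add atoms: chloromethyl methyl ether, COCCl
Why: MOM ether formation masks the ring B phenol, which would otherwise outcompete the aliphatic alcohol for the aryne in step 10.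

Step 8
Reactants: 12 1-[4-methoxy-3-(methoxymethoxy)phenyl]ethan-1-one; 13 dimethyl carbonate
Product: 14 methyl 3-[4-methoxy-3-(methoxymethoxy)phenyl]-3-oxopropanoate
Conditions: NaH, (MeO)2CO, THF, reflux; AcOH quench
Reagents that add atoms: none
Why: Crossed Claisen condensation of the ketone enolate with dimethyl carbonate, driven to completion by deprotonation of the β-keto ester that forms.

Step 9
Reactants: 14 methyl 3-[4-methoxy-3-(methoxymethoxy)phenyl]-3-oxopropanoate
Product: 15 methyl (S)-3-hydroxy-3-[4-methoxy-3-(methoxymethoxy)phenyl]propanoate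
Conditions: RuCl[(S,S)-TsDPEN](p-cymene) (1 mol %), HCO2H–Et3N (5:2), DMF, 30 °C
Reagents that add atoms: none
Why: Noyori asymmetric transfer hydrogenation: the divalent ruthenium hydride of the (S,S)-diamine complex recognises the aryl ketone through the arene CH/π contact and should deliver hydride to the Re face of the carbonyl, setting the carbinol carbon (the later C2) as (S).

Step 10
Reactants: 10 3-methoxy-5-(methoxymethoxy)-2-prenyl-6-(trimethylsilyl)phenyl trifluoromethanesulfonate (1.4 equiv); 15 methyl (S)-3-hydroxy-3-[4-methoxy-3-(methoxymethoxy)phenyl]propanoate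
Product: 18 (S)-5,3'-bis(methoxymethoxy)-7,4'-dimethoxy-8-prenylflavanone, via aryne 16 (not isolated), via arylpotassium ether 17 (not isolated)
Conditions: KF, 18-crown-6, 4 Å molecular sieves, THF (0.02 M), −20 to 0 °C; aq. NaH2PO4/Na2HPO4 (pH 7) quench
Reagents that add atoms: none
Why: Proposed new method: fluoride removes the silyl group of 10 and triflate leaves, giving aryne 16 (C4a≡C8a); the fluoride-activated hydroxyl of 15 adds at C8a as an alkoxide, and the C4a aryl anion 17 attacks the methyl ester six atoms away and expels methoxide, so that O1–C8a and C4–C4a form in one flask. The closest known reaction type is the fluoride-promoted annulation of arynes with methyl salicylates to xanthones (aryl ether formation, then acyl substitution by the aryl anion), together with the known low-temperature O-arylation of aliphatic alcohols by arynes; an aliphatic β-hydroxy ester as the partner is the extrapolation. Ring C closes by 6-exo-trig acyl substitution of the aryl anion on the ester carbonyl. No stereocentre is created: C2 comes from 15 with its C–O and C–H bonds untouched, so the (S) configuration is retained as long as base-induced retro-oxa-Michael opening of 18 is suppressed, for which the low temperature, the sieves (uptake of methanol) and the buffered quench are chosen. The step needs regioselectivity (oxygen at C8a, acyl at C4a), which the C5 MOM ether secures by polarising the aryne so that the nucleophile enters at the distal carbon and the charge develops at C4a beside oxygen, a bias the C8 prenyl group should not override. It also needs acylation to outrun protonation of the aryl anion, which dilution, the aprotic medium and the proximity of the ester favour.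

Step 11
Reactants: 18 (S)-5,3'-bis(methoxymethoxy)-7,4'-dimethoxy-8-prenylflavanone
Product: 19 (S)-5,3'-dihydroxy-7,4'-dimethoxy-8-prenylflavanone (CNP0228678.1)
Conditions: 3 M aq. HCl–MeOH (1:4), 45 °C
Reagents that add atoms: none
Why: Acid-catalysed acetal cleavage (MOM removal) with methanol trapping the methoxymethyl cation; the chelated C5 ether should fall first, the prenyl group has no free ortho-phenol to cyclise onto (it lies between the C7 methoxy group and O1), and C2 is not involved.

**Compound list**
1 | 5-methoxyresorcinol (5-methoxybenzene-1,3-diol) | COc1cc(O)cc(O)c1 | starting material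
2 | 3-methoxy-5-(methoxymethoxy)phenol | COCOc1cc(O)cc(OC)c1 | intermediate
3 | 3-methoxy-5-(methoxymethoxy)phenyl N,N-diethylcarbamate | CCN(CC)C(=O)Oc1cc(OC)cc(OCOC)c1 | intermediate
4 | [2-(diethylcarbamoyloxy)-4-methoxy-6-(methoxymethoxy)phenyl]lithium | CCN(CC)C(=O)Oc1cc(OC)cc(OCOC)c1[Li] | intermediate
5 | 5-methoxy-3-(methoxymethoxy)-2-(trimethylsilyl)phenyl N,N-diethylcarbamate | CCN(CC)C(=O)Oc1cc(OC)cc(OCOC)c1[Si](C)(C)C | intermediate
6 | prenyl bromide (1-bromo-3-methylbut-2-ene) | CC(C)=CCBr | starting material
7 | [2-(diethylcarbamoyloxy)-6-methoxy-4-(methoxymethoxy)-3-(trimethylsilyl)phenyl]lithium | CCN(CC)C(=O)Oc1c([Li])c(OC)cc(OCOC)c1[Si](C)(C)C | intermediate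
8 | 3-methoxy-5-(methoxymethoxy)-2-(3-methylbut-2-en-1-yl)-6-(trimethylsilyl)phenyl N,N-diethylcarbamate | CCN(CC)C(=O)Oc1c(CC=C(C)C)c(OC)cc(OCOC)c1[Si](C)(C)C | intermediate
9 | 3-methoxy-5-(methoxymethoxy)-2-(3-methylbut-2-en-1-yl)-6-(trimethylsilyl)phenol | Oc1c(CC=C(C)C)c(OC)cc(OCOC)c1[Si](C)(C)C | intermediate
10 | 3-methoxy-5-(methoxymethoxy)-2-(3-methylbut-2-en-1-yl)-6-(trimethylsilyl)phenyl trifluoromethanesulfonate | COCOc1cc(OC)c(CC=C(C)C)c(OS(=O)(=O)C(F)(F)F)c1[Si](C)(C)C | intermediate
11 | 3'-hydroxy-4'-methoxyacetophenone | CC(=O)c1ccc(OC)c(O)c1 | starting material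
12 | 1-[4-methoxy-3-(methoxymethoxy)phenyl]ethan-1-one | CC(=O)c1ccc(OC)c(OCOC)c1 | intermediate
13 | dimethyl carbonate | COC(=O)OC | starting material
14 | methyl 3-[4-methoxy-3-(methoxymethoxy)phenyl]-3-oxopropanoate | COC(=O)CC(=O)c1ccc(OC)c(OCOC)c1 | intermediate
15 | methyl (S)-3-hydroxy-3-[4-methoxy-3-(methoxymethoxy)phenyl]propanoate | COc1ccc([C@@H](O)CC(=O)OC)cc1OCOC | intermediate
16 | 1,2-didehydro-4-methoxy-6-(methoxymethoxy)-3-(3-methylbut-2-en-1-yl)benzene (C4a–C8a aryne) | COCOC1=CC(OC)=C(CC=C(C)C)C#C1 | intermediate
17 | methyl (S)-3-[4-methoxy-3-(methoxymethoxy)phenyl]-3-[3-methoxy-5-(methoxymethoxy)-2-prenyl-6-potassiophenoxy]propanoate | COc1ccc([C@@H](Oc2c(CC=C(C)C)c(OC)cc(OCOC)c2[K])CC(=O)OC)cc1OCOC | intermediate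
18 | (2S)-7-methoxy-5-(methoxymethoxy)-2-[4-methoxy-3-(methoxymethoxy)phenyl]-8-(3-methylbut-2-en-1-yl)-2,3-dihydro-4H-chromen-4-one | COc1ccc([C@@H]2CC(=O)c3c(OCOC)cc(OC)c(CC=C(C)C)c3O2)cc1OCOC | intermediate
19 | (2S)-5-hydroxy-2-(3-hydroxy-4-methoxyphenyl)-7-methoxy-8-(3-methylbut-2-en-1-yl)-2,3-dihydro-4H-chromen-4-one | COc1ccc([C@@H]2CC(=O)c3c(O)cc(OC)c(CC=C(C)C)c3O2)cc1O | target

**Step count**
Total: 11 steps. Longest linear sequence: 8 steps (steps 1 to 6, then 10 and 11).

**Steps most likely to fail**

Step 10. The C4a aryl anion may be protonated by 15 or by the methanol released before it reaches the ester, which would leave the open aryl ether. Methoxide may also open ring C by retro-oxa-Michael reaction and erode the configuration at C2. The fallback uses known chemistry, sets out from 10 and comes back at 18. Isovanillin is protected with MOMCl and i-Pr2NEt to 4-methoxy-3-(methoxymethoxy)benzaldehyde F1. Knoevenagel–Doebner condensation of this aldehyde with malonic acid (pyridine, piperidine, 90 °C) gives (E)-3-[4-methoxy-3-(methoxymethoxy)phenyl]acrylic acid F2. With CsF in THF at 125 °C in a sealed tube, 10 and F2 should undergo the known insertion of an aryne into the C–O bond of a carboxylic acid: the carboxylate adds at C8a and the acyl group moves to C4a, giving (E)-1-[2-hydroxy-4-methoxy-6-(methoxymethoxy)-3-prenylphenyl]-3-[4-methoxy-3-(methoxymethoxy)phenyl]prop-2-en-1-one F3. This chalcone has a single free phenol and should close by oxa-Michael addition, in the same flask or with NaOAc in EtOH at reflux, to racemic 5,3'-bis(methoxymethoxy)-7,4'-dimethoxy-8-prenylflavanone F4. Kinetic resolution by asymmetric transfer hydrogenation with RuCl[(R,R)-TsDPEN](p-cymene) and HCO2H–Et3N, run to about half conversion, is expected to reduce the (2R) enantiomer to the cis alcohol (2R,4R)-5,3'-bis(methoxymethoxy)-7,4'-dimethoxy-8-prenylflavan-4-ol F5. The unreduced (S) ketone is then separated by chromatography as 18.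

Step 4. The hindered aryllithium 7 may couple slowly with prenyl bromide or at its tertiary end, and the carbamoyl group may migrate (anionic ortho-Fries) as the mixture warms. The fallback sets out from 5 and comes back at 8. Compound 5 is lithiated as before and the aryllithium is quenched at −78 °C with allyl bromide, a faster electrophile with no regiochemical ambiguity, to give 2-allyl-3-methoxy-5-(methoxymethoxy)-6-(trimethylsilyl)phenyl N,N-diethylcarbamate F6. Olefin cross-metathesis of F6 with excess 2-methyl-2-butene, using the second-generation Grubbs catalyst RuCl2(=CHPh)(PCy3)(H2IMes) in CH2Cl2 at 40 °C, should then give 8.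

Step 5. Hydride attack on a carbamate carbonyl shielded by two ortho substituents may be incomplete, and forcing it may cost the silyl group. The fallback sets out from 5, comes back at 9 and bypasses steps 4 and 5. The carbamate is cleaved before the prenyl group is present: LiAlH4 in THF converts 5 into 5-methoxy-3-(methoxymethoxy)-2-(trimethylsilyl)phenol F7. Tsuji–Trost O-allylation with methyl 2-methylbut-3-en-2-yl carbonate and Pd(PPh3)4 (zerovalent palladium) in THF gives the tertiary ether [4-methoxy-2-(methoxymethoxy)-6-(2-methylbut-3-en-2-yloxy)phenyl]trimethylsilane F8. Aromatic Claisen rearrangement in toluene at 90 to 110 °C moves the allyl unit, with allylic inversion, to the only free ortho carbon (the other carries silicon) and should give the prenyl phenol 9 directly.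

**Further compounds**
F1 | step 10 | 4-methoxy-3-(methoxymethoxy)benzaldehyde | COCOc1cc(C=O)ccc1OC
F2 | step 10 | (E)-3-[4-methoxy-3-(methoxymethoxy)phenyl]acrylic acid | COCOc1cc(/C=C/C(=O)O)ccc1OC
F3 | step 10 | (E)-1-[2-hydroxy-4-methoxy-6-(methoxymethoxy)-3-prenylphenyl]-3-[4-methoxy-3-(methoxymethoxy)phenyl]prop-2-en-1-one | COCOc1cc(OC)c(CC=C(C)C)c(O)c1C(=O)/C=C/c1ccc(OC)c(OCOC)c1
F4 | step 10 | racemic 5,3'-bis(methoxymethoxy)-7,4'-dimethoxy-8-prenylflavanone | COc1ccc(C2CC(=O)c3c(OCOC)cc(OC)c(CC=C(C)C)c3O2)cc1OCOC
F5 | step 10 | (2R,4R)-5,3'-bis(methoxymethoxy)-7,4'-dimethoxy-8-prenylflavan-4-ol | COc1ccc([C@H]2C[C@@H](O)c3c(OCOC)cc(OC)c(CC=C(C)C)c3O2)cc1OCOC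
F6 | step 4 | 2-allyl-3-methoxy-5-(methoxymethoxy)-6-(trimethylsilyl)phenyl N,N-diethylcarbamate | CCN(CC)C(=O)Oc1c(CC=C)c(OC)cc(OCOC)c1[Si](C)(C)C
F7 | step 5 | 5-methoxy-3-(methoxymethoxy)-2-(trimethylsilyl)phenol | Oc1cc(OC)cc(OCOC)c1[Si](C)(C)C
F8 | step 5 | [4-methoxy-2-(methoxymethoxy)-6-(2-methylbut-3-en-2-yloxy)phenyl]trimethylsilane | C=CC(C)(C)Oc1cc(OC)cc(OCOC)c1[Si](C)(C)C
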